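The impurity is a small charge, 0.24 mM, yet I reckon it first: the step initiator + impurity -> spent initiator takes one initiator per impurity, and spent initiator carries no chain.

| setting | ochre | teal | red | south-west | east |
|---|---|---|---|---|---|
| free monomer | 0.40 M (fed, over 6.0 h) | 0.40 M (fed, over 6.0 h) | 0.40 M (fed, over 6.0 h) | 0.40 M (fed, over 6.0 h) | 0.40 M (fed, over 6.0 h) |
| pre-initiator | 2.5 mM | 3.8 mM | 7.5 mM | 2.0 mM | 8.0 mM |
| impurity | 0.24 mM | 0.24 mM | 0.24 mM | 0.24 mM | 0.24 mM |
| remark | run made earlier; the fed solution adds 0.20 times the starting volume | run made earlier; the fed solution adds 0.20 times the starting volume | run made earlier; the fed solution adds 0.20 times the starting volume | the fed solution adds 0.20 times the starting volume | the fed solution adds 0.20 times the starting volume |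
| time |  |  |  | 10 d | 10 d |

| run | time / d | monomer in chains / % | free monomer / % |
|---|---|---|---|
| ochre | 0.417 | 1 | 100 |
| ochre | 0.833 | 0 | 98 |
| ochre | 1.25 | 0 | 100 |
| ochre | 2.50 | 7 | 94 |
| ochre | 5.00 | 22 | 77 |
| teal | 0.417 | 0 | 101 |
| teal | 0.833 | 1 | 99 |
| teal | 1.25 | 1 | 98 |
| teal | 2.50 | 10 | 86 |
| teal | 5.00 | 32 | 68 |
| red | 0.417 | 0 | 101 |
| red | 1.25 | 7 | 95 |
| red | 2.50 | 18 | 84 |
| red | 4.00 | 46 | 56 |
| red | 5.00 | 53 | 40 |

(each reading ± 2 percentage points)

- charges are per starting volume, the dose included; the dosed solution carries all of it
- the average divides the monomer in chains by the number of chains begun, living and dead together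
- the earlier runs were read with a standard deviation of 2 percentage points
- steps thought possible: free monomer + initiator -> living end + monomer in chains; free monomer + living end -> monomer in chains + living end; monomer in chains + living end -> free monomer + living end; initiator + impurity -> spent initiator; pre-initiator <-> initiator
- the earlier runs do not show the number of chains; that part of a forecast is a guess

* which of the two ends with the longer chains by the average number of monomer units in a chain (chains begun, living or dead) ("neither" if they lie within 10 %) (south-west / east / neither)
* average number of monomer units in a chain (chains begun, living or dead) at the end, south-west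
* average number of monomer units in a chain (chains begun, living or dead) at the end, east

I count everything as fractions of the pre-initiator charge. Let a be the fraction that is no longer pre-initiator or initiator, and let s be the fraction spent on impurity, the impurity share. It is 0.120 in south-west and 0.0300 in east. I assume impurity, the limiting reagent of its step, gets used up. With x the fraction of free monomer in chains, the volume cancels:

chains begun = a − s

length = x · (free monomer charge / pre-initiator charge) / (a − s)

Now x. In ochre, the logarithm of the free monomer fraction grew by a factor of 4.22 from 2.50 d to 5.00 d, a reading with its scatter. So the rate climbs in ochre over that stretch. But the pre-initiator is finite, so for the doubling to 10 d I take a factor of 3, and I scale by the net chains, charge minus impurity. South-west scales from ochre and east from red: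

south-west: x = 45.7 %

east: x = 94.7 %

Taking a as the whole charge, I get lengths of 104 for south-west and 48.8 for east.

The forecast also names south-west, with 140 (90 to 220) and 62 (42 to 95), reckoning that “about 70% is activated by 10 d”. My lengths are shorter than its lengths.

The flask gives south-west, with 117 against 51.0.

    free monomer + initiator → living end + monomer in chains (k = 2.10 × 10⁻⁴ M⁻¹ s⁻¹)
    free monomer + living end → monomer in chains + living end, rate k2*[living end]*[free monomer] (k = 9.90 × 10⁻⁴ M⁻¹ s⁻¹)
    monomer in chains + living end → free monomer + living end, rate k3*[living end] as long as [monomer in chains] is above zero (k = 3.30 × 10⁻⁵ s⁻¹)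
    initiator + impurity → spent initiator (k = 1.40 M⁻¹ s⁻¹)
    pre-initiator ⇌ initiator (K = 2.40, k = 2.90 × 10⁻⁶ s⁻¹)

In south-west, reckoned on the charges, initiator has a half-life of 0.57 h against impurity alone and 0.096 d against free monomer alone, so the impurity step is faster by a factor of 4.00. Impurity stands at 0 % by 10.0 d, with spent initiator at 2.00 × 10⁻⁴ M. Of south-west's pre-initiator, 91.4 % has passed on by 10.0 d, not the forecast's 70%; of that, the share 0.120 is spent initiator, initiator holds 0.00670 of the charge and living ends hold 0.787. A neighbour flask, like south-west but charged with 0.0050 M of pre-initiator, has an impurity share of 0.0480 and ends at length 73.7.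

The numbers in the tables come from a simulation with constants of no real substance; the scatter is artificial.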